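## Analysis of the target

The target is a trans-fused decalin carrying a 2-methyl-1,4-benzoquinon-6-ylmethyl group. I number the decalin C1 (quaternary, methyl and quinonylmethyl), C2 (CHMe), C3, C4, C4a (angular CMe), C5 (CH with the 2-carboxyethyl chain), C6 (isopropylidene carbon), C7, C8, C8a (CH). Ring B is C1–C4 plus C4a and C8a, ring A is C5–C8 plus C4a and C8a. α is the face of H-8a and β the face of the angular methyl.

There are five stereocentres, (1S,2S,4aR,5S,8aR) in this numbering. The C1 and C4a methyls are both β and syn-diaxial. The quinonylmethyl group, the C2 methyl and H-8a are all α. The C5 chain is β (equatorial, cis to the angular methyl) and eclipses the exocyclic alkene.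

The quinone does not tolerate base, nucleophiles or reductants, so it is carried as a 2,5-dimethoxy-3-methylphenyl group and unveiled last. The tetrasubstituted C6 alkene next to a carboxylic acid chain is sensitive to strong acid (lactonisation, alkene migration).

The hard points are two quaternary carbons (one neopentyl to the arene), the contiguous C1/C2/C8a triad, the trans angular methyl, and a C5/C6 pattern with no carbonyl to steer it.

The strategy rests on one feature: the all-cis arrangement of the C1 arylmethyl group, the C2 methyl and H-8a is exactly what an endo [4+2] addition of an (E)-2-(arylmethyl)but-2-enal to a ring A vinylcyclohexene leaves behind. The formyl group then stands where the C1 methyl is needed.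

## Retrosynthetic reasoning

**Quinone last.** Quinone 33 is taken back to the hydroquinone dimethyl ether acid 32, so that no earlier step has to tolerate the quinone. Acid 32 comes from ester 31 by hydrolysis, placed before the oxidation because the quinone would not survive hydroxide.

**Isopropylidene.** In 31 the C6=C(exocyclic) double bond is cut, giving keto ester 30 and a three-carbon ketone partner. A reductive carbonyl–carbonyl coupling fixes the alkene between the two former carbonyl carbons. A tertiary alcohol and dehydration would have to choose between three β-positions (C5, C7, methyl) and would endanger C5.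

**C5 stereocentre.** The C6 carbonyl and the C5 hydrogen of 30 are traced through alcohol 29 to the C5=C6 alkene 27. Hydroboration puts oxygen on C6 and hydrogen on C5 from the α face, opposite the axial angular methyl. C5 is therefore set by C–H and not C–C bond formation: a carbon reagent would also enter from the α face and give the wrong epimer.

**C5 side chain.** The C5–chain bond is cut at the sp2 stage: 27 comes from enol triflate 26 and a zinc homoenolate. Triflate 26 comes from ketone 24, whose only enolisable position is C6, so no regiochemical question arises.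

**Angular methyl.** Ketone 24 comes from alcohol 23, and 23 from cyclopropyl carbinol 22 by hydrogenolysis of the C4–CH2 bond. The three-membered ring of 18 is put onto the C4=C4a alkene of 17 from the β face. The director is the C1 hydroxymethyl group of 17, which is the reduced formyl group of the cycloadduct: it is axial and lies directly over the β face of C4a. The C5 silyloxy group is left on the α face as a shield. A C5 carbinol inverted to β would be equatorial and close to the plane of the alkene, so it would discriminate the faces poorly; it is kept only as a reserve. After the cyclopropanation the same carbon is returned to the aldehyde (19) and reduced to the C1 methyl on the way to 22.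

**Key disconnection.** Adduct 16 is cut at C1–C8a and C2–C3 into diene 5 and enal 15. This removes ring B, three stereocentres and the arene attachment in one step. The forward reaction has to achieve ortho regiochemistry, endo formyl and approach anti to the silyloxy group.

**Enal.** Enal 15 is cut at its C2=C3 bond into 3-arylpropanal 10 and acetaldehyde 12. Both are enolisable, so the condensation is run as a directed aldol through imine 11. Aldehyde 10 goes back through 9 and 8 to salicylaldehyde 7 and phenol 6, whose only free ortho position is the one required.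

**Diene.** Diene 5 comes from iodide 4 by vinyl coupling; 4 comes from carbinol 3, made by enantioselective reduction of iodoenone 2, itself from enone 1.

## Alternatives that were turned down

**Alternative 1: lactone enolate Claisen ring contraction.** The disconnection is C1–C2 of ring B; ring B would arise by contraction of a six-membered lactone spanning C1 (acyl side) and C4 (alkoxy side, carrying an (E)-propenyl group) on a preformed ring A. In the forward step the silyl ketene acetal of that lactone undergoes a [3,3] shift: C1–C2 forms, C4–O breaks, and acid A1 results (C1 carboxyl α and methyl β, C2 methyl α, C3=C4 alkene, C5 dioxolane).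

- For: the angular methyl and the trans ring fusion are already in the bicyclic precursor, so no cyclopropane detour is needed. On that point it is stronger than the chosen route. The shift is intramolecular and makes the C1 quaternary centre reliably.
- Against: the lactone ring forces a boat-like transition state, so the C2 configuration depends on that boat being exclusive. The arene is absent: the carboxyl carbon must become the benzylic CH2 by aryl-metal addition to a neopentyl carbonyl and benzylic deoxygenation. The lactone needs its own stereocontrolled synthesis. A1 still carries its oxygen on C5, so the whole C5/C6 elaboration of the chosen route remains, plus hydrogenation of C3=C4.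
- Comparison: longer and linear. The chosen route gives up the early angular methyl but brings in the arene, C1, C2 and C8a in one convergent step.

**Alternative 2: trienal intramolecular Diels–Alder.** The disconnection is C1–C2 and C4a–C8a; both rings come from an acyclic (E,E,E)-trienal that already carries the C5 stereocentre and a C6 dioxolane. The Lewis acid-promoted or thermal [4+2] closes ring B as a cyclohexene and ring A through the tether, giving aldehyde A2.

- For: one step makes both rings and four stereocentres, with the C5 chain and the C6 oxygen in place and the angular methyl as a diene substituent. On ring A functionality it is clearly stronger: the chosen route spends seven steps there.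
- Against: the diene terminus that becomes C4a is fully substituted, which slows the cycloaddition and strains the s-cis conformer. The trans/cis ring fusion of such decatrienals is not dependable. The precursor is a long chain with three defined alkenes and a stereocentre. The arene must still be added through the C1 formyl group, and C3=C4 hydrogenated.
- Comparison: the chosen route is convergent from two short arms, and its risk lies in one intermolecular step and in functional-group chemistry, not in a long acyclic assembly.

**Alternative 3: conjugate allylation–aldol across a ring B enone.** The disconnection is C8a–C8 and C4a–C5; ring A carbons are appended to a ring B cyclohexenone that already holds the C1 quaternary centre and the arene. A titanium-mediated allylsilane addition at C8a, followed by capture of the enolate at C4a by an unsaturated three-carbon aldehyde, gives ketone A3. Ring A would be closed later by metathesis.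

- For: the arene is present from the start, and the angular methyl is the enone α-methyl, so C4a is made by enolate C–C bond formation without a cyclopropane. On that point it is stronger. The two new chains come out trans.
- Against: A3 has no C2 methyl and has a carbonyl at C4. The methyl must be introduced next to the quaternary C1 and cis to the arylmethyl group with weak facial control, and the carbonyl removed. The allylation face at C8a depends only on the difference between methyl and arylmethyl on C1. The enantiopure enone needs an asymmetric synthesis of its own. The aldol must form a quaternary centre.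
- Comparison: more stereochemical problems remain after the key step than in the chosen route, where the alkene geometry and the endo rule fix C1, C2 and C8a together.

Key step: step 11

## Route

Remarks on the chemistry: the arene is drawn from 4-methoxy-2-methylphenol (6). (3-Ethoxy-3-oxopropyl)zinc bromide, tributyl(vinyl)stannane, the formylmethylene ylide and the oxazaborolidine are taken as purchased reagents. Locants are those of the decalin numbering above.

Step 1
Reactants: 1 cyclohex-2-en-1-one
Product: 2 2-iodocyclohex-2-en-1-one
Conditions: I2, pyridine, CH2Cl2, 0 °C to rt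
Reagents that add atoms: iodine, II
Why: α-Iodination of an enone by conjugate addition of pyridine, iodination of the enolate and elimination is the standard entry to 2-iodoenones.

Step 2
Reactants: 2 2-iodocyclohex-2-en-1-one
Product: 3 (S)-2-iodocyclohex-2-en-1-ol
Conditions: (R)-2-methyl-CBS-oxazaborolidine (10 mol %), BH3·SMe2, THF, 0 °C
Reagents that add atoms: none
Why: CBS reduction; the iodovinyl arm acts as the large substituent, so the (R)-catalyst should deliver hydride to the face that gives the (S)-carbinol, and only 1,2-reduction is expected.

Step 3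
Reactants: 3 (S)-2-iodocyclohex-2-en-1-ol
Product: 4 (S)-tert-butyl[(2-iodocyclohex-2-en-1-yl)oxy]dimethylsilane
Conditions: TBSCl, imidazole, DMF, rt
Reagents that add atoms: tert-butyldimethylsilyl chloride, CC(C)(C)[Si](C)(C)Cl
Why: Standard silylation of a secondary alcohol; the bulky silyl ether is the later facial control element.

Step 4
Reactants: 4 (S)-tert-butyl[(2-iodocyclohex-2-en-1-yl)oxy]dimethylsilane
Product: 5 (S)-tert-butyldimethyl[(2-vinylcyclohex-2-en-1-yl)oxy]silane
Conditions: CH2=CHSnBu3, Pd(PPh3)4 (5 mol %), DMF, 80 °C
Reagents that add atoms: tributyl(vinyl)stannane, C=C[Sn](CCCC)(CCCC)CCCC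
Why: Stille coupling of an alkenyl iodide with a vinylstannane proceeds with retention at the sp2 carbon and does not touch the carbinol centre.

Step 5
Reactants: 6 4-methoxy-2-methylphenol
Product: 7 2-hydroxy-5-methoxy-3-methylbenzaldehyde
Conditions: MgCl2, Et3N, (CH2O)n, MeCN, reflux
Reagents that add atoms: paraformaldehyde (as formaldehyde), C=O
Why: Magnesium phenoxide-directed ortho-formylation; the only free position ortho to the hydroxyl is the one needed, and the hydroxymethyl intermediate is oxidised in the flask by a second formaldehyde.

Step 6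
Reactants: 7 2-hydroxy-5-methoxy-3-methylbenzaldehyde
Product: 8 2,5-dimethoxy-3-methylbenzaldehyde
Conditions: MeI, K2CO3, DMF, rt
Reagents that add atoms: iodomethane, CI
Why: Williamson O-methylation of the phenol.

Step 7
Reactants: 8 2,5-dimethoxy-3-methylbenzaldehyde
Product: 9 (E)-3-(2,5-dimethoxy-3-methylphenyl)prop-2-enal
Conditions: Ph3P=CHCHO (1.05 equiv), toluene, 80 °C
Reagents that add atoms: (triphenylphosphoranylidene)acetaldehyde, O=CC=P(c1ccccc1)(c1ccccc1)c1ccccc1
Why: Wittig reaction of a stabilised ylide with an aromatic aldehyde gives the (E)-enal; one equivalent limits a second homologation.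

Step 8
Reactants: 9 (E)-3-(2,5-dimethoxy-3-methylphenyl)prop-2-enal
Product: 10 3-(2,5-dimethoxy-3-methylphenyl)propanal
Conditions: H2 (1 atm), 5% Pd/C, EtOAc, rt, stopped after one equivalent
Reagents that add atoms: none
Why: Palladium hydrogenates the conjugated C=C much faster than the aldehyde, so the saturated aldehyde should be obtained selectively.

Step 9
Reactants: 10 3-(2,5-dimethoxy-3-methylphenyl)propanal
Product: 11 N-cyclohexyl-3-(2,5-dimethoxy-3-methylphenyl)propan-1-imine
Conditions: cyclohexylamine, MgSO4, Et2O, 0 °C to rt; filtered, concentrated, used crude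
Reagents that add atoms: cyclohexylamine, NC1CCCCC1
Why: Imine condensation driven by the drying agent; the imine is the handle for a directed aldol.

Step 10
Reactants: 11 N-cyclohexyl-3-(2,5-dimethoxy-3-methylphenyl)propan-1-imine; 12 acetaldehyde
Product: 15 (E)-2-(2,5-dimethoxy-3-methylbenzyl)but-2-enal, via lithium aza-enolate 13 (not isolated), via β-hydroxy imine 14 (not isolated)
Conditions: LiN(iPr)2, THF, −78 to 0 °C; then 12, −78 °C; then aq. oxalic acid, THF, rt to 60 °C
Reagents that add atoms: water, O
Why: Directed aldol condensation through the lithiated imine fixes which aldehyde is the nucleophile and so avoids self-condensation of either partner. Acidic hydrolysis with warming frees the aldehyde and dehydrates the aldol to the (E)-enal (methyl trans to formyl), the thermodynamic isomer of a 2-alkylbut-2-enal.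

Step 11
Reactants: 5 (S)-tert-butyldimethyl[(2-vinylcyclohex-2-en-1-yl)oxy]silane; 15 (E)-2-(2,5-dimethoxy-3-methylbenzyl)but-2-enal
Product: 16 (1R,2S,5S,8aS)-5-[(tert-butyldimethylsilyl)oxy]-1-(2,5-dimethoxy-3-methylbenzyl)-2-methyl-1,2,3,5,6,7,8,8a-octahydronaphthalene-1-carbaldehyde (formyl β; arylmethyl, C2 methyl, H-8a and silyloxy α; C4=C4a alkene)
Conditions: BF3·OEt2 (0.5 equiv), 5 (1.5 equiv), CH2Cl2, −78 to −30 °C
Reagents that add atoms: none
Why: BF3 binds the formyl oxygen of 15, and the complex adds suprafacially to the s-cis diene of 5 in a concerted but asynchronous [4+2] cycloaddition; the C2–C3 bond (enal β-carbon to the vinyl CH2) is more advanced than the C1–C8a bond. The closest known reaction type is the Lewis acid-catalysed Diels–Alder reaction of 1-vinylcyclohexenes with tiglic-type enals. Ring B is closed as a cyclohexene by the intermolecular cycloaddition itself, and the new alkene lies at C4=C4a. C1 and C2 copy the (E)-geometry of 15, so the arylmethyl group and the C2 methyl come out cis. C8a is set relative to C1 by the endo orientation of the BF3-bound formyl group, which the bulky arylmethyl arm reinforces by preferring the exo region; formyl ends up trans to H-8a. The absolute configuration comes from the C5 silyloxy group, which sits pseudoaxial to avoid A(1,2) strain with the vinyl group and blocks one diene face, so the enal should add anti to it. The step needs ortho regiochemistry, which is secured because the advanced bond forms at the unhindered CH2 terminus while the hindered quaternary carbon bonds late to the ring terminus. Low temperature is meant to keep the allylic silyl ether intact.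

Step 12
Reactants: 16 octalin aldehyde
Product: 17 [(1R,2S,5S,8aR)-5-[(tert-butyldimethylsilyl)oxy]-1-(2,5-dimethoxy-3-methylbenzyl)-2-methyl-1,2,3,5,6,7,8,8a-octahydronaphthalen-1-yl]methanol
Conditions: NaBH4, MeOH/THF, 0 °C
Reagents that add atoms: none
Why: Borohydride reduction of the non-enolisable neopentyl aldehyde; it reveals the axial β-hydroxymethyl group that directs the next step.

Step 13
Reactants: 17 hydroxymethyl octalin
Product: 18 cyclopropane of 17: a CH2 bridges C4 and C4a on the β face (cis to the C1 hydroxymethyl, trans to H-8a and to the C5 silyloxy group)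
Conditions: Et2Zn (5 equiv), CH2I2 (10 equiv), CH2Cl2, 0 °C to rt
Reagents that add atoms: diiodomethane, ICI
Why: Hydroxyl-directed Simmons–Smith cyclopropanation (Furukawa variant): the zinc alkoxide of the axial C1 hydroxymethyl lies over the β face of C4a, while the α face is shielded by the axial C5 silyloxy group and the axial C2 methyl. The CH2 should therefore be delivered to the β face, which sets C4a.

Step 14
Reactants: 18 cyclopropyl alcohol
Product: 19 the corresponding C1 aldehyde (formyl β; β-cyclopropane; C5 silyloxy α)
Conditions: Dess–Martin periodinane, NaHCO3, CH2Cl2, rt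
Reagents that add atoms: none
Why: Dess–Martin oxidation of a hindered primary alcohol under neutral conditions that leave the cyclopropane and the silyl ether alone.

Step 15
Reactants: 19 cyclopropyl aldehyde
Product: 22 cyclopropyl carbinol with C1 β-methyl (C1 α-arylmethyl, C2 α-methyl, 4β,4aβ-methylene bridge, C5 α-hydroxyl, H-8a α), via hydrazone 20 (not isolated), via silyl ether 21 (not isolated)
Conditions: N2H4·H2O, KOH, diethylene glycol, 130 then 200 °C; then Bu4NF, THF, 60 °C on the crude
Reagents that add atoms: none
Why: Wolff–Kishner reduction (Huang-Minlon conditions) of the non-enolisable aldehyde gives the C1 methyl; the cyclopropane is not conjugated to the carbonyl and should be inert. Fluoride then removes the silyl group, so any silyl ether already cleaved by the hot alkali converges on the same alcohol.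

Step 16
Reactants: 22 cyclopropyl carbinol
Product: 23 trans-decalin-5α-ol with 1α-(2,5-dimethoxy-3-methylbenzyl), 1β-methyl, 2α-methyl, 4aβ-methyl and H-8a α
Conditions: H2 (3 atm), PtO2, AcOH, rt
Reagents that add atoms: none
Why: Catalytic hydrogenolysis of an alkylcyclopropane opens the least hindered bond, here C4–CH2, so the bridging carbon stays on C4a as the β angular methyl with retention. The tetrasubstituted arene should be reduced far more slowly at this pressure.

Step 17
Reactants: 23 decalin-5α-ol
Product: 24 trans-decalin-5-one with 1α-(2,5-dimethoxy-3-methylbenzyl), 1β-methyl, 2α-methyl, 4aβ-methyl and H-8a α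
Conditions: Dess–Martin periodinane, CH2Cl2, rt
Reagents that add atoms: none
Why: Dess–Martin oxidation of the secondary alcohol; the ketone has no epimerisable α-centre.

Step 18
Reactants: 24 decalin-5-one
Product: 26 C5 enol triflate of 24 (C5=C6 alkene), via potassium enolate 25 (not isolated)
Conditions: KN(SiMe3)2, THF, −78 °C; then PhNTf2, −78 to 0 °C
Reagents that add atoms: N-phenylbis(trifluoromethanesulfonimide), O=S(=O)(N(c1ccccc1)S(=O)(=O)C(F)(F)F)C(F)(F)F
Why: C4a is quaternary, so only C6 can be deprotonated and the enol triflate is regiochemically unambiguous.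

Step 19
Reactants: 26 enol triflate
Product: 27 ethyl 3-(decalin-5-en-5-yl)propanoate: the C5=C6 alkene carrying CH2CH2CO2Et on C5 (other substituents as in 24)
Conditions: BrZnCH2CH2CO2Et (0.5 M in THF), Pd(PPh3)4 (5 mol %), THF/DMA, 60 °C
Reagents that add atoms: (3-ethoxy-3-oxopropyl)zinc bromide, CCOC(=O)CC[Zn]Br
Why: Negishi coupling of an alkenyl triflate with a zinc homoenolate; an enol triflate next to a quaternary carbon couples readily, and no stereocentre is involved.

Step 20
Reactants: 27 alkenyl ester
Product: 29 ethyl 3-(6α-hydroxy-trans-decalin-5β-yl)propanoate (H-5 α; other substituents as in 24), via alkylborane 28 (not isolated)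
Conditions: BH3·THF (2.5 equiv), THF, 0 °C to rt; then NaBO3·4H2O, THF/H2O, rt
Reagents that add atoms: sodium perborate, [Na+].[O-]B1OO1
Why: Hydroboration of the trisubstituted alkene puts boron on C6 and hydrogen on C5, syn and from the α face opposite the axial angular methyl (the same bias as in steroidal 5-enes). This sets C5 (H α, chain β) and C6; perborate oxidises the C–B bond with retention and spares the ester.

Step 21
Reactants: 29 hydroxy ester
Product: 30 ethyl 3-(6-oxo-trans-decalin-5β-yl)propanoate (H-5 α)
Conditions: Dess–Martin periodinane, NaHCO3, CH2Cl2, rt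
Reagents that add atoms: none
Why: Dess–Martin oxidation; C5 is now α to the ketone, but its equatorial chain is the thermodynamically preferred arrangement, so no epimerisation is expected.

Step 22
Reactants: 30 keto ester
Product: 31 ethyl 3-[6-(propan-2-ylidene)-trans-decalin-5β-yl]propanoate (H-5 α)
Conditions: TiCl3(DME)1.5, Zn–Cu couple, DME, reflux; then 30 and acetone (5 equiv) added slowly, reflux
Reagents that add atoms: acetone, CC(C)=O
Why: Mixed McMurry coupling: low-valent titanium joins the two ketones as a pinacolate and deoxygenates it, placing the tetrasubstituted alkene exactly between C6 and the isopropyl carbon. Excess acetone favours the cross product, the hindered ketone should not dimerise, and an ester is tolerated at short reaction times.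

Step 23
Reactants: 31 isopropylidene ester
Product: 32 3-[(1S,2S,4aR,5S,8aR)-1-(2,5-dimethoxy-3-methylbenzyl)-1,2,4a-trimethyl-6-(propan-2-ylidene)decahydronaphthalen-5-yl]propanoic acid
Conditions: LiOH·H2O, THF/MeOH/H2O, rt; then 1 M HCl to pH 4 at 0 °C
Reagents that add atoms: lithium hydroxide, [Li+].[OH-]
Why: Saponification is placed before the quinone is formed, because the quinone is base-sensitive; brief, cold, mild acidification avoids lactonisation onto the alkene.

Step 24
Reactants: 32 dimethoxyaryl acid
Product: 33 3-[(1S,2S,4aR,5S,8aR)-1,2,4a-trimethyl-1-[(5-methyl-3,6-dioxocyclohexa-1,4-dien-1-yl)methyl]-6-(propan-2-ylidene)decahydronaphthalen-5-yl]propanoic acid (CNP0271365.1)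
Conditions: (NH4)2Ce(NO3)6 (2.5 equiv), MeCN/H2O (2:1), 0 °C, 15 min
Reagents that add atoms: water, O
Why: Oxidative demethylation of a hydroquinone dimethyl ether by tetravalent cerium: the arene radical cation forms at a lower potential than the alkene is oxidised, water supplies both carbonyl oxygens, and the short cold reaction limits acid-promoted side reactions.

## Compound list

1 | cyclohex-2-en-1-one | O=C1C=CCCC1 | starting material
2 | 2-iodocyclohex-2-en-1-one | O=C1CCCC=C1I | intermediate
3 | (S)-2-iodocyclohex-2-en-1-ol | IC1=CCCC[C@@H]1O | intermediate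
4 | (S)-tert-butyl[(2-iodocyclohex-2-en-1-yl)oxy]dimethylsilane | IC1=CCCC[C@@H]1O[Si](C)(C)C(C)(C)C | intermediate
5 | (S)-tert-butyldimethyl[(2-vinylcyclohex-2-en-1-yl)oxy]silane | C=CC1=CCCC[C@@H]1O[Si](C)(C)C(C)(C)C | intermediate
6 | 4-methoxy-2-methylphenol | COc1ccc(O)c(C)c1 | starting material
7 | 2-hydroxy-5-methoxy-3-methylbenzaldehyde | O=Cc1cc(OC)cc(C)c1O | intermediate
8 | 2,5-dimethoxy-3-methylbenzaldehyde | O=Cc1cc(OC)cc(C)c1OC | intermediate
9 | (E)-3-(2,5-dimethoxy-3-methylphenyl)prop-2-enal | O=C/C=C/c1cc(OC)cc(C)c1OC | intermediate
10 | 3-(2,5-dimethoxy-3-methylphenyl)propanal | O=CCCc1cc(OC)cc(C)c1OC | intermediate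
11 | N-cyclohexyl-3-(2,5-dimethoxy-3-methylphenyl)propan-1-imine | C1CCCCC1N=CCCc1cc(OC)cc(C)c1OC | intermediate
12 | acetaldehyde | CC=O | starting material
13 | lithium aza-enolate of 11 (not isolated) | [Li]N(C1CCCCC1)C=CCc1cc(OC)cc(C)c1OC | intermediate
14 | 2-(2,5-dimethoxy-3-methylbenzyl)-3-hydroxybutanal N-cyclohexylimine, diastereomer mixture (not isolated) | CC(O)C(Cc1cc(OC)cc(C)c1OC)C=NC1CCCCC1 | intermediate
15 | (E)-2-(2,5-dimethoxy-3-methylbenzyl)but-2-enal | C/C=C(/C=O)Cc1cc(OC)cc(C)c1OC | intermediate
16 | (1R,2S,5S,8aS)-5-[(tert-butyldimethylsilyl)oxy]-1-(2,5-dimethoxy-3-methylbenzyl)-2-methyl-1,2,3,5,6,7,8,8a-octahydronaphthalene-1-carbaldehyde | COc1cc(C)c(OC)c(C[C@]2(C=O)[C@H]3CCC[C@H](O[Si](C)(C)C(C)(C)C)C3=CC[C@@H]2C)c1 | intermediate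
17 | C1 hydroxymethyl analogue of 16 | COc1cc(C)c(OC)c(C[C@]2(CO)[C@H]3CCC[C@H](O[Si](C)(C)C(C)(C)C)C3=CC[C@@H]2C)c1 | intermediate
18 | 4β,4aβ-methylene-bridged (cyclopropane) alcohol from 17 | COc1cc(C)c(OC)c(C[C@]2(CO)[C@H]3CCC[C@H](O[Si](C)(C)C(C)(C)C)[C@@]34C[C@H]4C[C@@H]2C)c1 | intermediate
19 | C1 aldehyde of 18 | COc1cc(C)c(OC)c(C[C@]2(C=O)[C@H]3CCC[C@H](O[Si](C)(C)C(C)(C)C)[C@@]34C[C@H]4C[C@@H]2C)c1 | intermediate
20 | hydrazone of 19 (not isolated) | COc1cc(C)c(OC)c(C[C@]2(C=NN)[C@H]3CCC[C@H](O[Si](C)(C)C(C)(C)C)[C@@]34C[C@H]4C[C@@H]2C)c1 | intermediate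
21 | C1-methyl cyclopropane silyl ether (not isolated) | COc1cc(C)c(OC)c(C[C@]2(C)[C@H]3CCC[C@H](O[Si](C)(C)C(C)(C)C)[C@@]34C[C@H]4C[C@@H]2C)c1 | intermediate
22 | C1-methyl cyclopropyl carbinol (C5 α-OH) | COc1cc(C)c(OC)c(C[C@]2(C)[C@H]3CCC[C@H](O)[C@@]34C[C@H]4C[C@@H]2C)c1 | intermediate
23 | 1α-(2,5-dimethoxy-3-methylbenzyl)-1β,2α,4aβ-trimethyl-trans-decalin-5α-ol (H-8a α) | COc1cc(C)c(OC)c(C[C@]2(C)[C@H]3CCC[C@H](O)[C@]3(C)CC[C@@H]2C)c1 | intermediate
24 | 1α-(2,5-dimethoxy-3-methylbenzyl)-1β,2α,4aβ-trimethyl-trans-decalin-5-one (H-8a α) | COc1cc(C)c(OC)c(C[C@]2(C)[C@H]3CCCC(=O)[C@]3(C)CC[C@@H]2C)c1 | intermediate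
25 | potassium C5 enolate of 24 (not isolated) | COc1cc(C)c(OC)c(C[C@]2(C)[C@H]3CCC=C(O[K])[C@]3(C)CC[C@@H]2C)c1 | intermediate
26 | C5 enol triflate of 24 (C5=C6) | COc1cc(C)c(OC)c(C[C@]2(C)[C@H]3CCC=C(OS(=O)(=O)C(F)(F)F)[C@]3(C)CC[C@@H]2C)c1 | intermediate
27 | ethyl 3-(decal-5-en-5-yl)propanoate, substituents as in 24 | COc1cc(C)c(OC)c(C[C@]2(C)[C@H]3CCC=C(CCC(=O)OCC)[C@]3(C)CC[C@@H]2C)c1 | intermediate
28 | C6 α-alkylborane from 27 (not isolated) | COc1cc(C)c(OC)c(C[C@]2(C)[C@H]3CC[C@H](B)[C@@H](CCC(=O)OCC)[C@]3(C)CC[C@@H]2C)c1 | intermediate
29 | ethyl 3-(6α-hydroxy-trans-decalin-5β-yl)propanoate, H-5 α | COc1cc(C)c(OC)c(C[C@]2(C)[C@H]3CC[C@H](O)[C@@H](CCC(=O)OCC)[C@]3(C)CC[C@@H]2C)c1 | intermediate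
30 | ethyl 3-(6-oxo-trans-decalin-5β-yl)propanoate, H-5 α | COc1cc(C)c(OC)c(C[C@]2(C)[C@H]3CCC(=O)[C@@H](CCC(=O)OCC)[C@]3(C)CC[C@@H]2C)c1 | intermediate
31 | ethyl 3-[6-(propan-2-ylidene)-trans-decalin-5β-yl]propanoate, H-5 α | COc1cc(C)c(OC)c(C[C@]2(C)[C@H]3CCC(=C(C)C)[C@@H](CCC(=O)OCC)[C@]3(C)CC[C@@H]2C)c1 | intermediate
32 | 3-[(1S,2S,4aR,5S,8aR)-1-(2,5-dimethoxy-3-methylbenzyl)-1,2,4a-trimethyl-6-(propan-2-ylidene)decahydronaphthalen-5-yl]propanoic acid | COc1cc(C)c(OC)c(C[C@]2(C)[C@H]3CCC(=C(C)C)[C@@H](CCC(=O)O)[C@]3(C)CC[C@@H]2C)c1 | intermediate
33 | CNP0271365.1, the quinone acid | CC1=CC(=O)C=C(C[C@]2(C)[C@H]3CCC(=C(C)C)[C@@H](CCC(=O)O)[C@]3(C)CC[C@@H]2C)C1=O | target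

## Step count and risk

Total step count: 24. Longest linear sequence: 20 steps (steps 5–24, from 6); the diene arm (steps 1–4) joins at step 11.

Least certain steps:

**Step 11 (key step).** The trisubstituted enal with a bulky α-arm is a sluggish dienophile. The amount of Lewis acid or the temperature needed to drive it may ionise or desilylate the allylic silyl ether, polymerise the diene, or erode endo and facial selectivity. Fallback: change the mode of activation from a Lewis acid complex to a cationic dienophile. Enal 15 is converted into its dioxolane, 2-[(E)-1-(2,5-dimethoxy-3-methylphenyl)but-2-en-2-yl]-1,3-dioxolane F1 (1,2-bis(trimethylsilyloxy)ethane, catalytic Me3SiOTf, −78 °C). F1 is combined with 5 under catalytic Me3SiOTf at −78 °C; the alkoxyallyl cation is a far stronger dienophile and should show the same regio-, endo- and facial preferences. The product is the dioxolane of the cycloadduct F2, which is hydrolysed (pyridinium p-toluenesulfonate, wet acetone) to return at 16.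

**Step 13.** The director is remote (bishomoallylic) and the alkene is trisubstituted and hindered on both faces, so slow conversion, O-methylation of the alcohol or poor facial selectivity may result. Fallback: move the director to C5. Setting out from 16, Wolff–Kishner reduction gives the C1-methyl silyl ether F3, and Bu4NF gives the allylic 5α-alcohol F4. Mitsunobu inversion (4-nitrobenzoic acid, PPh3, diisopropyl azodicarboxylate) gives the 5β-ester F5, and K2CO3 in MeOH the allylic 5β-alcohol F6. Hydroxyl-directed Simmons–Smith cyclopropanation gives the β-cyclopropyl carbinol F7, and hydrogenolysis (H2, PtO2, AcOH) the decalin-5β-ol F8. Dess–Martin oxidation returns at 24. The equatorial 5β-hydroxyl lies close to the alkene plane, so its facial preference is less predictable; this is why it is the reserve and not the first choice.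

**Step 20.** Addition of borane to the hindered trisubstituted alkene may be slow enough for reduction of the ethyl ester to compete. Fallback: carry the chain without a carbonyl. Setting out from 26, Stille coupling with allyltributylstannane (Pd(PPh3)4, LiCl, THF, reflux) gives the 5-allyl diene F9. Double hydroboration (9-BBN for the terminal alkene, then BH3·THF for the ring alkene; NaOH, H2O2) gives the diol F10 with the same α-face delivery at C5. Jones oxidation (CrO3, H2SO4, acetone, 0 °C) gives the keto acid F11, and esterification (EtI, K2CO3, DMF) returns at 30.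

**Step 22.** The hindered α-branched ketone may be reduced to the alcohol or stall at the pinacol stage while acetone homocouples, and long contact with low-valent titanium may involve the ester. Fallback: build the alkene by addition and extrusion. Setting out from 30, the lithium enolate of S-phenyl 2-methylpropanethioate (LiN(iPr)2, THF, −78 to 0 °C) adds to the ketone and closes to the spiro β-lactone F12. Warming F12 in toluene (80–110 °C, silica gel) loses CO2 stereospecifically and returns at 31. This is the known thiol ester enolate β-lactone synthesis followed by thermal decarboxylation; the tertiary alkoxide must be kept cold to avoid attack on the side-chain ester.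

**Step 24.** Over-oxidation of the electron-rich tetrasubstituted alkene, or acid-promoted lactonisation of the acid onto it in the strongly acidic oxidant, may compete with quinone formation. Fallback: separate demethylation from oxidation. Setting out from 32, nucleophilic demethylation with n-BuSLi in HMPA at 110 °C gives the hydroquinone acid F13 under non-acidic conditions. Mild oxidation of F13 with Ag2O in Et2O (or air) returns at 33.

## Further compounds

F1 | step 11 | 2-[(E)-1-(2,5-dimethoxy-3-methylphenyl)but-2-en-2-yl]-1,3-dioxolane | C/C=C(/C1OCCO1)Cc1cc(OC)cc(C)c1OC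
F2 | step 11 | 1,3-dioxolane acetal of adduct 16 | COc1cc(C)c(OC)c(C[C@]2(C4OCCO4)[C@H]3CCC[C@H](O[Si](C)(C)C(C)(C)C)C3=CC[C@@H]2C)c1
F3 | step 13 | C1-methyl octalin 5α-silyl ether (C4=C4a) | COc1cc(C)c(OC)c(C[C@]2(C)[C@H]3CCC[C@H](O[Si](C)(C)C(C)(C)C)C3=CC[C@@H]2C)c1
F4 | step 13 | C1-methyl octalin-5α-ol (C4=C4a) | COc1cc(C)c(OC)c(C[C@]2(C)[C@H]3CCC[C@H](O)C3=CC[C@@H]2C)c1
F5 | step 13 | C1-methyl octalin-5β-yl 4-nitrobenzoate | COc1cc(C)c(OC)c(C[C@]2(C)[C@H]3CCC[C@@H](OC(=O)c4ccc(cc4)[N+](=O)[O-])C3=CC[C@@H]2C)c1
F6 | step 13 | C1-methyl octalin-5β-ol (C4=C4a) | COc1cc(C)c(OC)c(C[C@]2(C)[C@H]3CCC[C@@H](O)C3=CC[C@@H]2C)c1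
F7 | step 13 | 4β,4aβ-methylene-bridged 5β-ol | COc1cc(C)c(OC)c(C[C@]2(C)[C@H]3CCC[C@@H](O)[C@@]34C[C@H]4C[C@@H]2C)c1
F8 | step 13 | 1α-(2,5-dimethoxy-3-methylbenzyl)-1β,2α,4aβ-trimethyl-trans-decalin-5β-ol | COc1cc(C)c(OC)c(C[C@]2(C)[C@H]3CCC[C@@H](O)[C@]3(C)CC[C@@H]2C)c1
F9 | step 20 | 5-allyl-decal-5-ene, substituents as in 24 | COc1cc(C)c(OC)c(C[C@]2(C)[C@H]3CCC=C(CC=C)[C@]3(C)CC[C@@H]2C)c1
F10 | step 20 | 5β-(3-hydroxypropyl)-trans-decalin-6α-ol, H-5 α | COc1cc(C)c(OC)c(C[C@]2(C)[C@H]3CC[C@H](O)[C@@H](CCCO)[C@]3(C)CC[C@@H]2C)c1
F11 | step 20 | 3-(6-oxo-trans-decalin-5β-yl)propanoic acid, H-5 α | COc1cc(C)c(OC)c(C[C@]2(C)[C@H]3CCC(=O)[C@@H](CCC(=O)O)[C@]3(C)CC[C@@H]2C)c1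
F12 | step 22 | spiro β-lactone at C6 (3,3-dimethyloxetan-2-one; C6 epimers converge) | COc1cc(C)c(OC)c(C[C@]2(C)[C@H]3CCC4(OC(=O)C4(C)C)[C@@H](CCC(=O)OCC)[C@]3(C)CC[C@@H]2C)c1
F13 | step 24 | hydroquinone acid (2,5-dihydroxy-3-methylbenzyl analogue of 32) | Cc1cc(O)cc(C[C@]2(C)[C@H]3CCC(=C(C)C)[C@@H](CCC(=O)O)[C@]3(C)CC[C@@H]2C)c1O
A1 | alternative 1 | trans-fused 5,5-ethylenedioxy-1β,2α,4aβ-trimethyl-octal-3-ene-1α-carboxylic acid (H-8a α) | OC(=O)[C@]2(C)[C@H]3CCCC4(OCCO4)[C@]3(C)C=C[C@@H]2C
A2 | alternative 2 | methyl 3-(6,6-ethylenedioxy-1α-formyl-1β,2α,4aβ-trimethyl-trans-octal-3-en-5β-yl)propanoate (H-8a α) | O=C[C@]2(C)[C@H]3CCC4(OCCO4)[C@@H](CCC(=O)OC)[C@]3(C)C=C[C@@H]2C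
A3 | alternative 3 | 3-allyl-4-(2,5-dimethoxy-3-methylbenzyl)-2-(1-hydroxyallyl)-2,4-dimethylcyclohexan-1-one | COc1cc(C)c(OC)c(C[C@]2(C)[C@@H](CC=C)[C@](C)([C@@H](O)C=C)C(=O)CC2)c1
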